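## Retrosynthetic overview

1. The ring B quinone comes from a para-methoxyphenol. That phenol comes from the only aryl C–H of a 2,3,4,6-tetramethoxyphenyl group (lithiation, borylation, oxidation, then PhI(OAc)2). This is done last, so only ring B carries a free OH when the oxidant is added.
2. The chroman ether comes from a 3-arylchroman-2-one. The lactone C=O is reduced to CH2 and the heterocycle stays closed.
3. The key disconnection is C3–C1'. The lactone α-carbon is made electrophilic as the rhodium carbenoid of the α-diazolactone, an enolonium equivalent. It is attacked by the nucleophilic C–H carbon of 1,2,3,5-tetramethoxybenzene, and a chiral dirhodium carboxylate sets C3.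
4. The α-diazolactone comes from 6,7,8-trimethoxychroman-2-one, which comes from oxidative C–H lactonisation of 3-(3,4,5-trimethoxyphenyl)propanoic acid.
5. Ring order: rings A and B are bought as benzenes, the pyran ring (ring C) is closed in the first step, and the quinone is formed in the last step.

Assumption: the SMILES is read as the (3S) enantiomer, and the Rh2(NTTL)4 enantiomer that gives this sense of induction is the one used; the first run shows the sense, and either hand of the catalyst comes from the corresponding tert-leucine.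

## Route

Step 1
Reactants: 1 3-(3,4,5-trimethoxyphenyl)propanoic acid
Product: 2 6,7,8-trimethoxychroman-2-one
Conditions: PhI(OCOCF3)2 (1.2 equiv), BF3·OEt2 (1.5 equiv), CF3CO2H, rt
Reagents that add atoms: none
Why: Oxidative C–H lactonisation with trivalent iodine: the arene is oxidised to its radical cation, the tethered carboxylic acid traps it at the free ortho carbon (para to a coplanar methoxy group, both ortho sites being equivalent), and loss of a second electron and a proton gives the six-membered aryl lactone, which is less electron-rich than 1 and is not oxidised further; no stereocentre is formed.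

Step 2
Reactants: 2 6,7,8-trimethoxychroman-2-one
Product: 4 3-diazo-6,7,8-trimethoxychroman-2-one, via trifluoroacetyl lactone 3 (not isolated)
Conditions: LiN(SiMe3)2, THF, −78 °C; CF3CO2CH2CF3; aq HCl wash; then 4-AcNHC6H4SO2N3, Et3N, H2O (1 equiv), MeCN, rt
Reagents that add atoms: 4-acetamidobenzenesulfonyl azide, CC(=O)Nc1ccc(cc1)S(=O)(=O)N=[N+]=[N-] (N2 in 4); 2,2,2-trifluoroethyl trifluoroacetate, O=C(OCC(F)(F)F)C(F)(F)F (CF3CO in 3 only)
Why: Detrifluoroacetylative diazo transfer (Regitz type): C-trifluoroacetylation of the lithium enolate at −78 °C makes C3–H acidic enough to accept N2 from the sulfonyl azide under Et3N, and the activating acyl group leaves on the sulfonamide, so the aryl ester never meets a nucleophilic base.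

Step 3
Reactants: 4 3-diazo-6,7,8-trimethoxychroman-2-one; 5 1,2,3,5-tetramethoxybenzene
Product: 7 (3S)-6,7,8-trimethoxy-3-(2,3,4,6-tetramethoxyphenyl)chroman-2-one, via rhodium carbenoid 6 (not isolated)
Conditions: Rh2(NTTL)4 [dirhodium tetrakis(N-1,8-naphthaloyl-tert-leucinate)] (1 mol %, the enantiomer that delivers (3S)-7), 5 (4 equiv), PhMe/CH2Cl2, −78 °C, slow addition of 4
Reagents that add atoms: none
Why: Proposed new method: loss of N2 at the dirhodium core turns C3, normally the nucleophilic enolate carbon of the lactone, into an electrophilic carbenoid (an enolonium equivalent) that is attacked by the equally nucleophilic C4–H carbon of 5 (ortho, ortho and para to methoxy groups) in a Friedel–Crafts-type aromatic substitution, and the arenium proton passes to C3 while rhodium is still bound, so the carbene face left open by the chiral crown of the four tert-leucinate ligands fixes (S)-C3; the low temperature, the bulky carboxylates, the ring constraint and the excess arene hold back the competing 1,2-hydride shift from C4; the closest known reaction types are the dirhodium tetracarboxylate-catalysed enantioselective C–H functionalisation of indoles with α-alkyl-α-diazoesters and the intermolecular trapping of cyclic α-diazocarbonyl compounds in preference to β-hydride migration.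

Step 4
Reactants: 7 (3S)-6,7,8-trimethoxy-3-(2,3,4,6-tetramethoxyphenyl)chroman-2-one
Product: 9 (3S)-6,7,8-trimethoxy-3-(2,3,4,6-tetramethoxyphenyl)chroman, via aluminium lactolate 8 (not isolated)
Conditions: i-Bu2AlH (1.1 equiv), CH2Cl2, −78 °C; then Et3SiH (5 equiv), BF3·OEt2 (2.5 equiv), −78 → −30 °C
Reagents that add atoms: diisobutylaluminium hydride, CC(C)C[AlH]CC(C)C (i-Bu2Al in 8 only; 9 gains hydrogen only)
Why: Partial reduction of the aryl lactone stops at the tetrahedral aluminium lactolate at −78 °C, and ionic hydrogenation (Et3SiH with a Lewis acid) of the derived cyclic oxocarbenium ion gives the ether; the medium is never basic and hydride capture at low temperature outruns loss of the C3 proton, so (S)-C3 is kept.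

Step 5
Reactants: 9 (3S)-6,7,8-trimethoxy-3-(2,3,4,6-tetramethoxyphenyl)chroman
Product: 12 2,3,4,6-tetramethoxy-5-[(3S)-6,7,8-trimethoxychroman-3-yl]phenol, via aryllithium 10 (not isolated), via dimethyl arylboronate 11 (not isolated)
Conditions: n-BuLi (1.3 equiv), THF, 0 °C; B(OMe)3, −78 °C → rt; AcOH, 30% aq H2O2, 0 °C → rt
Reagents that add atoms: hydrogen peroxide, OO (O of the new OH in 12); n-butyllithium, [Li]CCCC (Li in 10 only); trimethyl borate, COB(OC)OC (B(OMe)2 in 11 only)
Why: Directed ortho-metalation picks the only C–H flanked by two methoxy groups (C5' of ring B) over the singly activated C5–H of ring A, and borylation followed by the peroxide-induced 1,2-shift of aryl from boron to oxygen gives the phenol; the far less acidic C3–H is not touched.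

Step 6
Reactants: 12 2,3,4,6-tetramethoxy-5-[(3S)-6,7,8-trimethoxychroman-3-yl]phenol
Product: 13 2,3,5-trimethoxy-6-[(3S)-6,7,8-trimethoxychroman-3-yl]cyclohexa-2,5-diene-1,4-dione (target)
Conditions: PhI(OAc)2 (1.1 equiv), MeCN/H2O 4:1, 0 °C, 15 min
Reagents that add atoms: water, O
Why: Oxidative demethylation of a para-methoxyphenol: trivalent iodine binds only the free phenol, water adds at the para carbon and the hemiketal loses methanol to give the 1,4-quinone, while the fully etherified ring A is inert to this oxidant without Lewis acid and the near-neutral medium leaves C3 configurationally intact.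

## Compound list

1 | 3-(3,4,5-trimethoxyphenyl)propanoic acid | COc1cc(CCC(=O)O)cc(OC)c1OC | starting material
2 | 6,7,8-trimethoxychroman-2-one | COc1cc2CCC(=O)Oc2c(OC)c1OC | intermediate
3 | 6,7,8-trimethoxy-3-(trifluoroacetyl)chroman-2-one | COc1cc2CC(C(=O)C(F)(F)F)C(=O)Oc2c(OC)c1OC | intermediate
4 | 3-diazo-6,7,8-trimethoxychroman-2-one | COc1cc2CC(=[N+]=[N-])C(=O)Oc2c(OC)c1OC | intermediate
5 | 1,2,3,5-tetramethoxybenzene | COc1cc(OC)c(OC)c(OC)c1 | starting material
6 | rhodium carbenoid of 4 (C3 bound to one rhodium of Rh2(NTTL)4; second rhodium and carboxylate ligands left out of the SMILES) | COc1cc2CC(=[Rh])C(=O)Oc2c(OC)c1OC | intermediate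
7 | (3S)-6,7,8-trimethoxy-3-(2,3,4,6-tetramethoxyphenyl)chroman-2-one | COc1cc(OC)c(OC)c(OC)c1[C@H]2C(=O)Oc3c(cc(OC)c(OC)c3OC)C2 | intermediate
8 | diisobutylaluminium (3S)-6,7,8-trimethoxy-3-(2,3,4,6-tetramethoxyphenyl)chroman-2-olate (both C2 epimers) | COc1cc(OC)c(OC)c(OC)c1[C@H]2C(O[Al](CC(C)C)CC(C)C)Oc3c(cc(OC)c(OC)c3OC)C2 | intermediate
9 | (3S)-6,7,8-trimethoxy-3-(2,3,4,6-tetramethoxyphenyl)chroman | COc1cc(OC)c(OC)c(OC)c1[C@H]2COc3c(cc(OC)c(OC)c3OC)C2 | intermediate
10 | {2,3,4,6-tetramethoxy-5-[(3S)-6,7,8-trimethoxychroman-3-yl]phenyl}lithium | COc1c([Li])c(OC)c(OC)c(OC)c1[C@H]2COc3c(cc(OC)c(OC)c3OC)C2 | intermediate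
11 | dimethyl {2,3,4,6-tetramethoxy-5-[(3S)-6,7,8-trimethoxychroman-3-yl]phenyl}boronate | COc1c(B(OC)OC)c(OC)c(OC)c(OC)c1[C@H]2COc3c(cc(OC)c(OC)c3OC)C2 | intermediate
12 | 2,3,4,6-tetramethoxy-5-[(3S)-6,7,8-trimethoxychroman-3-yl]phenol | COc1c(O)c(OC)c(OC)c(OC)c1[C@H]2COc3c(cc(OC)c(OC)c3OC)C2 | intermediate
13 | 2,3,5-trimethoxy-6-[(3S)-6,7,8-trimethoxychroman-3-yl]cyclohexa-2,5-diene-1,4-dione | COC1=C(OC)C(=O)C([C@H]2COc3c(cc(OC)c(OC)c3OC)C2)=C(OC)C1=O | target

## Step count and risks

Total step count: 6. Longest linear sequence: 6 (1 → 2 → 4 → 7 → 9 → 12 → 13); compound 5 enters as bought.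

**Step 3 is the most at risk.** The benzylic C4–H can migrate to the carbene carbon and aromatise the lactone to the coumarin. The ee can also erode if the proton reaches C3 only after rhodium has left.

- The fallback sets out from 2 and comes back at 7. It keeps the same polarity but makes the bond and sets the configuration in separate operations.
- Lactone 2 is silylated (LiN(SiMe3)2, t-BuMe2SiCl, THF, −78 °C) to 2-(tert-butyldimethylsilyloxy)-6,7,8-trimethoxy-4H-chromene F1.
- PhI(OAc)2 with BF3·OEt2 in CH2Cl2 at −78 °C turns F1 into the trivalent-iodine enolonium species 3-[acetoxy(phenyl)-λ3-iodanyl]-6,7,8-trimethoxychroman-2-one F2.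
- F2 is intercepted in the same flask by 5 to give racemic 6,7,8-trimethoxy-3-(2,3,4,6-tetramethoxyphenyl)chroman-2-one F3.
- F3 is converted (LiN(SiMe3)2, Me3SiCl, THF, −78 °C) into the geometry-locked cyclic ketene acetal 6,7,8-trimethoxy-3-(2,3,4,6-tetramethoxyphenyl)-2-(trimethylsilyloxy)-4H-chromene F4.
- Catalytic enantioselective protonation of F4 (chiral BINOL-derived disulfonimide, MeOH as proton source, low temperature) delivers 7.

**Step 1 comes next.** The acid may attack the ipso carbon instead and give a spirodienone, or give the 5,6,7-trimethoxy isomer after an alkyl shift.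

- The fallback sets out from 1 and comes back at 2. It fixes the regiochemistry through C–C rather than C–O bond formation.
- Intramolecular Friedel–Crafts acylation (P2O5 in MeSO3H, rt) can only give 5,6,7-trimethoxyindan-1-one F5.
- Baeyer–Villiger oxidation of F5 (mCPBA, cat. TsOH, CH2Cl2), with migration of the electron-rich aryl group, inserts oxygen between the carbonyl carbon and ring A to give 2.

**Step 4 is third.** The aryl lactolate may collapse and be over-reduced. The oxocarbenium ion may also lose the C3 proton to give the 4H-chromene, which would erode the ee.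

- The fallback sets out from 7 and comes back at 9. It avoids any cation next to C3.
- LiAlH4 (THF, −78 → 0 °C) opens the lactone fully to 6-[(2S)-3-hydroxy-2-(2,3,4,6-tetramethoxyphenyl)propyl]-2,3,4-trimethoxyphenol F6.
- Intramolecular Mitsunobu etherification (PPh3, DIAD, THF, 0 °C) closes the O1–C2 bond by displacement at the primary carbon to give 9.

## Further compounds

F1 | step 3 | 2-(tert-butyldimethylsilyloxy)-6,7,8-trimethoxy-4H-chromene | COc1cc2CC=C(O[Si](C)(C)C(C)(C)C)Oc2c(OC)c1OC
F2 | step 3 | 3-[acetoxy(phenyl)-λ3-iodanyl]-6,7,8-trimethoxychroman-2-one | COc1cc2CC(I(OC(C)=O)c3ccccc3)C(=O)Oc2c(OC)c1OC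
F3 | step 3 | racemic 6,7,8-trimethoxy-3-(2,3,4,6-tetramethoxyphenyl)chroman-2-one | COc1cc(OC)c(OC)c(OC)c1C2C(=O)Oc3c(cc(OC)c(OC)c3OC)C2
F4 | step 3 | 6,7,8-trimethoxy-3-(2,3,4,6-tetramethoxyphenyl)-2-(trimethylsilyloxy)-4H-chromene | COc1cc(OC)c(OC)c(OC)c1C2=C(O[Si](C)(C)C)Oc3c(cc(OC)c(OC)c3OC)C2
F5 | step 1 | 5,6,7-trimethoxyindan-1-one | COc1cc2CCC(=O)c2c(OC)c1OC
F6 | step 4 | 6-[(2S)-3-hydroxy-2-(2,3,4,6-tetramethoxyphenyl)propyl]-2,3,4-trimethoxyphenol | COc1cc(OC)c(OC)c(OC)c1[C@@H](CO)Cc1cc(OC)c(OC)c(OC)c1O
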